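The data were generated by integration on assumed constants, noise included.

The constant you want here is a level K: the amount of starting material s (c of starting material, in percent of its charge) at which ring and open dimer grow alike.

all flasks: starting material 0.50 M

|  | activator | capture agent | protic impurity | temperature | remark | time |
|---|---|---|---|---|---|---|
| Sunday's | 0.95 equiv | 0.50 M | 0.013 M | 28 °C | run made earlier |  |
| Wednesday's | 0.95 equiv | 0.50 M | 0.050 M | 44 °C | run made earlier |  |
| delta | 0.950 equiv | 0.500 M | 0.0250 M | 20 °C |  | 8.0 min |
| gamma | 0.950 equiv | 0.500 M | 0.0250 M |  | at 20 °C until 2.5 min, from then on at 50 °C | 8.0 min |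
| theta | 0.950 equiv | 0.500 M | 0.0250 M | 50 °C |  | 8.0 min |

| run | time / min | ring / % | open dimer / % | trapped intermediate / % |
|---|---|---|---|---|
| Sunday's | 0.667 | 5.3 | 10.3 | 0.4 |
| Sunday's | 1.00 | 9.3 | 15.8 | 1.7 |
| Sunday's | 2.00 | 17.9 | 25.7 | 2.7 |
| Sunday's | 3.00 | 22.1 | 31.0 | 1.9 |
| Sunday's | 5.00 | 27.5 | 35.1 | 3.6 |
| Sunday's | 8.00 | 30.8 | 36.6 | 2.7 |
| Wednesday's | 0.200 | 7.5 | 8.0 | 1.4 |
| Wednesday's | 0.333 | 12.8 | 15.5 | 1.2 |
| Wednesday's | 0.667 | 21.4 | 20.6 | 1.8 |
| Wednesday's | 1.00 | 25.2 | 24.8 | 1.4 |
| Wednesday's | 1.50 | 30.3 | 27.5 | 2.2 |
| Wednesday's | 2.50 | 32.5 | 28.7 | 2.0 |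

(standard deviation of a reading: 0.5 percentage points)

- percent here means starting material units held: one open dimer counts as two
- the analysis behind the earlier runs scatters by 0.5 percentage points, standard deviation

- which flask leads in share of ring in all that became ring or open dimer or trapped intermediate ("all alike" within 1.5 percentage points) (delta / gamma / theta / all alike)
- share of ring in all that became ring or open dimer or trapped intermediate, delta
- share of ring in all that became ring or open dimer or trapped intermediate, gamma
- share of ring in all that became ring or open dimer or trapped intermediate, theta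

1. Suppose ring closes from one molecule while open dimer takes a second starting material, so that d(ring)/d(open dimer) = K/s. With ds = −d(ring) − d(open dimer), this integrates in closed form: the ring made from s_a down to s_b is K ln[(K + s_a)/(K + s_b)].

2. Now the floor. At their last readings, Sunday's run holds 70.1% as products and Wednesday's 63.2%. Let each protic impurity remove one starting material: that is 2.60% and 10.0%, and the totals become 72.7% and 73.2%. Sunday's sum is still rising, from 66.2% at 5.00 min to its last reading, so these two totals show no common floor. As a working guess I take Wednesday's remainder, 26.8%, as the end level of the new flasks, though it may move with temperature. With impurity at 5.00%, that guess leaves 68.2% to convert into products.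

3. Ring shares at those readings are 43.9% and 51.4%. Inverting the closed form gives K = 46.1% on Sunday and 59.0% on Wednesday. Taking ln K as linear in temperature gives 40.8% at 20 °C and 64.7% at 50 °C. This hot crossover level is the one to carry.

4. The ladder of times: Sunday's run stood at 66.0% of its last sum at 2.00 min, Wednesday's at 69.3% at 0.667 min. Scaled the same way, that time is 0.442 min at 50 °C and 3.46 min at 20 °C, against a run of 8.0 min. So I reckon theta reaches the guessed floor early. On the same guess I reckon that delta ends at s = 31.8%. I reckon gamma at 57.0% at the change, and from there I let it fall to the guessed floor with the hot K.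

5. My shares: delta 40.4%, gamma 46.7%, theta 52.9%, with theta ahead.

The forecast names theta, with 39%, 47% and 54%, on the ground "This fits ring closure being first order and dimer formation involving a second molecule."

The flasks give 38.1% for delta, 49.2% for gamma and 54.3% for theta, so theta leads.

    2 activator → homo dimer (k = 0.229 M⁻¹ min⁻¹, Ea = 73.0 kJ mol⁻¹)
    starting material + activator → activated form (k = 0.541 M⁻¹ min⁻¹, Ea = 60.0 kJ mol⁻¹)
    activated form → ring (k = 0.528 min⁻¹, Ea = 75.0 kJ mol⁻¹)
    starting material + protic impurity → quenched substrate (k = 1.12 M⁻¹ min⁻¹, Ea = 61.0 kJ mol⁻¹)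
    capture agent + activated form → trapped intermediate (k = 0.143 M⁻¹ min⁻¹, Ea = 50.0 kJ mol⁻¹)
    starting material + activated form → open dimer (k = 1.42 M⁻¹ min⁻¹, Ea = 58.0 kJ mol⁻¹)
    (constants at 20 °C)

In theta at 0.203 min, the activated form passes into ring 2.2 times as fast as into open dimer. Each open dimer holds two units, so K/s is this ratio divided by two, 1.11. With the 27.7% starting material left in theta, the carried 64.7% gives a share of 52.6%. Scaled to 75 °C, K becomes 95.1%, and with 37.6% left that repeat of theta reckons at 59.6%, where its simulated share is 62.8%.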